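If we treat a share and a decay constant as frozen over the late part of these runs, the flask comes down to those two numbers.

in all of them: free catalyst 6.5 mM
- noon: substrate 0.13 M; partner 0.12 M; protic impurity 0.039 M; run made earlier
- dusk: substrate 0.13 M; partner 0.18 M; protic impurity 0.039 M; run made earlier
- winter: substrate 0.20 M; partner 0.234 M; protic impurity 0.039 M; run made earlier
- flask: substrate 0.13 M; partner 0.234 M; protic impurity 0.0390 M; time 4.0 h

| run | time / h | substrate / % | target / % |
|---|---|---|---|
| noon | 0.333 | 56.4 | 6.5 |
| noon | 0.667 | 51.7 | 9.9 |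
| noon | 1.00 | 49.4 | 15.4 |
| noon | 1.33 | 46.2 | 19.4 |
| noon | 1.50 | 44.4 | 20.9 |
| noon | 2.00 | 41.5 | 24.1 |
| noon | 2.50 | 40.4 | 30.7 |
| dusk | 0.133 | 63.8 | 2.5 |
| dusk | 0.333 | 54.4 | 8.5 |
| dusk | 0.667 | 48.8 | 16.5 |
| dusk | 1.00 | 44.9 | 22.2 |
| dusk | 1.33 | 41.3 | 28.5 |
| dusk | 2.00 | 34.8 | 39.5 |
| dusk | 2.50 | 31.2 | 44.2 |
| winter | 0.200 | 60.8 | 4.6 |
| winter | 0.333 | 55.5 | 9.5 |
| winter | 0.667 | 49.7 | 16.8 |
| winter | 1.33 | 40.7 | 29.8 |
| winter | 2.50 | 31.2 | 46.8 |

(each reading ± 0.5 percentage points)

- amount of substrate in percent of the substrate charged, at 12 min, 1.0 h and 4.0 h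

- steps under discussion: substrate + free catalyst <-> free catalyst + open intermediate; free catalyst + open intermediate <-> catalyst intermediate; partner + protic impurity -> quenched reagent; partner + catalyst intermediate -> free catalyst + target

Substrate drops fast at first while little target appears, and after that it stays a steady share of W, the percentage of the charge that is not yet target. At the last reading of the three runs that share averages 0.576. We treat the late fall of W as exponential (pseudo-first-order), with decay constant λ, and read 0.129 h⁻¹ from noon and 0.212 h⁻¹ from dusk. Those runs have the same substrate charge. Usable partner u, the partner charged minus the protic impurity charged, is 0.0810 M in noon and 0.141 M in dusk, and λ/u reads 4.43 × 10⁻⁴ M⁻¹ s⁻¹ in noon and 4.17 × 10⁻⁴ M⁻¹ s⁻¹ in dusk. Their mean, 4.30 × 10⁻⁴ M⁻¹ s⁻¹, is κ, the decay constant of W per unit of usable partner.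

Our first way uses κ. The flask has the substrate charge of noon and dusk and u = 0.195 M, so λ = 0.302 h⁻¹. Dusk's line traced back to zero time starts W at 94.8%. Substrate is then 40.4% at 1.0 h and 16.3% at 4.0 h.

Our second way takes the winter run, which has the flask's partner charge, and carries its own λ of 0.237 h⁻¹ from its last reading. That gives 43.7% and 21.5%, so the two ways part. Winter is the one that cheats: its λ/u of 3.38 × 10⁻⁴ M⁻¹ s⁻¹ is lower than κ, and it carries more substrate than the flask. We keep the first way. At 12 min the winter run is still falling fast, to 55.5% by 0.333 h, so we do not use the exponential line there and take winter's reading at that time, 60.8%.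

The forecast, which differs somewhat from our figures, gave 60.3%, 41% and 12%, calling the last “the least certain value”.

The flask gives 58.5%, 41.0% and 15.2%, on this scheme:

    substrate + free catalyst ⇌ free catalyst + open intermediate (K = 0.710, k = 0.380 M⁻¹ s⁻¹)
    free catalyst + open intermediate ⇌ catalyst intermediate (K = 24.0 M⁻¹, k = 1.90 M⁻¹ s⁻¹)
    partner + protic impurity → quenched reagent (k = 0.00370 M⁻¹ s⁻¹)
    partner + catalyst intermediate → free catalyst + target (k = 0.0190 M⁻¹ s⁻¹)

In the flask at 4.0 h target stands at 73.4%, and substrate is 0.571 of W. Carried to twice the time, κ gives 4.88% of substrate, and the flask then holds 4.69% of substrate.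

(All runs come from a simulation with made-up constants, and the scatter is random.)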